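Numbering: coumarin locants; unit A unprimed (joined at C8), unit B primed (the 7'-hydroxy unit, joined at C6'); ring A and ring B are the benzene rings of the two units.
Cuts: pyranone of unit A at O1-C2, C2-C3 and C4-C4a; pyranone of unit B at O1'-C2' and C3'-C4'; then ring B at C4a'-C5', and the chain at C5'-C6' and C7'-C8'.
Enabling feature: around ring B the carbons CH3-C5'-C6'-C7'-C8'-C8a'-C4a'-C4' are one unbranched chain oxygenated on every second carbon (C5' carbonyl lost as water, C7'-OH, C8a'-O, C4' carboxyl), and ring A sits on C6', which lies between two ketones in the open chain.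
Forward: 3,5-dimethoxytoluene gives the arylacetic acid (the C8-C6' bond is made here as an aryl-CH2 bond), the chain is assembled on a dioxinone (C7'-C8', then C5'-C6'), aldol aromatization builds ring B, then the pyranone of B, then acetylation, demethylation and pyranone closure on ring A, then debenzylation.
Stereochemistry: there is no stereocentre; the C6'-C8 axis arises as a racemate when ring A loses its symmetry in step 9.
Key step: step 5

Assumption: the target is drawn without an axial descriptor, so the racemic atropisomer mixture is taken as the goal; compounds 19 to 25 are racemic about the biaryl axis.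

Step 1
Reactants: 1 3,5-dimethoxytoluene
Product: 3 2-(2,6-dimethoxy-4-methylphenyl)ethanol, via aryllithium 2 (not isolated)
Conditions: n-BuLi, THF, 0 °C to rt; ethylene oxide (solution in THF), 0 °C to rt; aq. HCl
Reagents that add atoms: ethylene oxide, C1CO1
Why: Directed ortho-metalation puts lithium on the carbon between the two methoxy groups, and SN2 opening of ethylene oxide by the aryllithium attaches the two carbons that become C6' and C7'.

Step 2
Reactants: 3 2-(2,6-dimethoxy-4-methylphenyl)ethanol
Product: 5 (2,6-dimethoxy-4-methylphenyl)acetic acid, via arylacetaldehyde 4 (not isolated)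
Conditions: TEMPO (cat.), PhI(OAc)2 (2.2 equiv), MeCN/H2O, rt
Reagents that add atoms: water, O
Why: Oxoammonium (TEMPO) oxidation with PhI(OAc)2 as terminal oxidant takes a primary alcohol through the aldehyde hydrate to the acid without chlorinating or oxidizing the electron-rich ring.

Step 3
Reactants: 5 (2,6-dimethoxy-4-methylphenyl)acetic acid; 6 2,2,6-trimethyl-4H-1,3-dioxin-4-one
Product: 9 6-[3-(2,6-dimethoxy-4-methylphenyl)-2-oxopropyl]-2,2-dimethyl-4H-1,3-dioxin-4-one, via acid chloride 7 (not isolated), via lithium dienolate 8 (not isolated)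
Conditions: 5, (COCl)2, DMF (cat.), CH2Cl2, 0 °C to rt, evaporation; 6 (2.2 equiv), LiN(SiMe3)2 (2.2 equiv), THF, -78 °C; addition of 7, -78 °C; aq. HCl
Reagents that add atoms: none
Why: Claisen-type acylation, in which the lithium dienolate of the dioxinone reacts with the acid chloride at its gamma carbon and a second equivalent of dienolate takes up the acidic proton of the keto-dioxinone formed.

Step 4
Reactants: 9 6-[3-(2,6-dimethoxy-4-methylphenyl)-2-oxopropyl]-2,2-dimethyl-4H-1,3-dioxin-4-one; 10 N-methoxy-N-methylacetamide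
Product: 12 6-[3-(2,6-dimethoxy-4-methylphenyl)-2,4-dioxopentyl]-2,2-dimethyl-4H-1,3-dioxin-4-one, via dilithium dianion 11 (not isolated)
Conditions: LiN(CHMe2)2 (2.3 equiv), THF, -78 °C; 10, -78 to -20 °C; aq. HCl
Reagents that add atoms: none
Why: Acylation of a ketone alpha,alpha'-dianion (Weinreb ketone synthesis), in which the later-formed and more basic benzylic terminus attacks the N-methoxy-N-methylamide and the chelated tetrahedral adduct prevents over-addition; the new carbon is enolizable and has no fixed configuration.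

Step 5
Reactants: 12 6-[3-(2,6-dimethoxy-4-methylphenyl)-2,4-dioxopentyl]-2,2-dimethyl-4H-1,3-dioxin-4-one
Product: 14 6-(2,6-dimethoxy-4-methylphenyl)-7-hydroxy-2,2,5-trimethyl-4H-1,3-benzodioxin-4-one, via cyclic aldol adduct 13 (not isolated)
Conditions: Et3N (3 equiv), CH2Cl2, rt; then 1 M aq. HCl, rt
Reagents that add atoms: none
Why: Et3N generates the extended enolate of the vinylogous ester, whose alpha carbon (dioxinone C5, the future C4a') adds to the acetyl carbonyl (the future C5'), and carbinol 13 then loses water under acid while the C7' ketone enolizes, so that ring B is formed as a resorcylate. This is the known biomimetic aldol aromatization of diketo-dioxinones, the laboratory counterpart of the polyketide cyclization that leads to orsellinic acid. The one new ring closes in a 6-(enolexo)-exo-trig aldol mode, the only pairing of nucleophilic carbon and carbonyl in 12 that gives a six-membered carbocycle. No stereocentre remains, since the sp3 centres of 13 are erased on aromatization and the new aryl-aryl bond is not a stereogenic axis while ring A is still symmetric. The step needs carbon cyclization to win over oxygen cyclization to a pyranone and over Claisen-type closures, which the acetonide secures by blocking the carboxyl terminus while the amine base favours the carbon nucleophile. The acetonide also leaves C8a'-O and the C4' carboxyl tied together with only C7'-OH free, and the crowded biaryl bond needs no cross-coupling because the aryl group rides on an sp3 carbon until the ring aromatizes.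

Step 6
Reactants: 14 6-(2,6-dimethoxy-4-methylphenyl)-7-hydroxy-2,2,5-trimethyl-4H-1,3-benzodioxin-4-one
Product: 15 7-(benzyloxy)-6-(2,6-dimethoxy-4-methylphenyl)-2,2,5-trimethyl-4H-1,3-benzodioxin-4-one
Conditions: BnBr, K2CO3, acetone, 50 °C
Reagents that add atoms: benzyl bromide, BrCc1ccccc1
Why: Williamson ether synthesis on the only free phenol, which removes the para phenoxide that would otherwise deactivate the acyl carbon toward the enolate of step 7.

Step 7
Reactants: 15 7-(benzyloxy)-6-(2,6-dimethoxy-4-methylphenyl)-2,2,5-trimethyl-4H-1,3-benzodioxin-4-one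
Product: 17 7-(benzyloxy)-6-(2,6-dimethoxy-4-methylphenyl)-4-hydroxy-5-methyl-2H-chromen-2-one, via tert-butyl keto ester 16 (not isolated)
Conditions: tert-butyl acetate, LiN(CHMe2)2 (3.5 equiv each), THF, -78 °C; 15, -78 to 0 °C; AcOH, extractive work-up; crude 16 in toluene, 110 °C
Reagents that add atoms: tert-butyl acetate, CC(=O)OC(C)(C)C
Why: Claisen condensation of the ester enolate with the acyl acetal (an activated aryl ester) releases acetone and the C8a' phenol, and on heating the tert-butyl beta-keto ester loses tert-butanol to an acylketene that the neighbouring phenol traps to close the lactone as a 4-hydroxycoumarin.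

Step 8
Reactants: 17 7-(benzyloxy)-6-(2,6-dimethoxy-4-methylphenyl)-4-hydroxy-5-methyl-2H-chromen-2-one
Product: 18 7-(benzyloxy)-6-(2,6-dimethoxy-4-methylphenyl)-4-methoxy-5-methyl-2H-chromen-2-one
Conditions: Me2SO4, K2CO3, acetone, reflux
Reagents that add atoms: dimethyl sulfate, COS(=O)(=O)OC
Why: O-Alkylation of the vinylogous acid with dimethyl sulfate and K2CO3 is the standard route to 4-methoxycoumarins, and the benzyl ether keeps C7'-O from being methylated.

Step 9
Reactants: 18 7-(benzyloxy)-6-(2,6-dimethoxy-4-methylphenyl)-4-methoxy-5-methyl-2H-chromen-2-one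
Product: 19 6-(3-acetyl-2,6-dimethoxy-4-methylphenyl)-7-(benzyloxy)-4-methoxy-5-methyl-2H-chromen-2-one
Conditions: AcCl, TiCl4, CH2Cl2, -78 to -20 °C
Reagents that add atoms: acetyl chloride, CC(Cl)=O
Why: Friedel-Crafts acylation goes to ring A because two methoxy groups activate it ortho and para far beyond the coumarin ring, its two free positions are equivalent and the first acetyl group shuts off a second; the axis becomes stereogenic here and forms without control as the racemate.

Step 10
Reactants: 19 6-(3-acetyl-2,6-dimethoxy-4-methylphenyl)-7-(benzyloxy)-4-methoxy-5-methyl-2H-chromen-2-one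
Product: 20 6-(3-acetyl-2-hydroxy-6-methoxy-4-methylphenyl)-7-hydroxy-4-methoxy-5-methyl-2H-chromen-2-one
Conditions: BCl3 (excess), pentamethylbenzene, CH2Cl2, -78 to 0 °C; MeOH/H2O
Reagents that add atoms: none
Why: Chelation-controlled ether cleavage, in which BCl3 held by the acetyl oxygen removes only the ortho methyl group and spares the para methoxy group and the methyl enol ether of unit B, while the benzyl ether, which cannot survive BCl3, is cleaved on purpose with pentamethylbenzene taking up the benzyl cation.

Step 11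
Reactants: 20 6-(3-acetyl-2-hydroxy-6-methoxy-4-methylphenyl)-7-hydroxy-4-methoxy-5-methyl-2H-chromen-2-one
Product: 21 6-(3-acetyl-2-hydroxy-6-methoxy-4-methylphenyl)-7-(benzyloxy)-4-methoxy-5-methyl-2H-chromen-2-one
Conditions: BnBr (1.05 equiv), K2CO3, acetone, rt
Reagents that add atoms: benzyl bromide, BrCc1ccccc1
Why: Selective Williamson benzylation, since the C7' phenol is the more acidic and accessible one whereas the ring A phenol is locked in a hydrogen bond to the acetyl group and is flanked on both sides.

Step 12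
Reactants: 21 6-(3-acetyl-2-hydroxy-6-methoxy-4-methylphenyl)-7-(benzyloxy)-4-methoxy-5-methyl-2H-chromen-2-one
Product: 23 8-[7-(benzyloxy)-4-methoxy-5-methyl-2-oxo-2H-chromen-6-yl]-4-hydroxy-7-methoxy-5-methyl-2H-chromen-2-one, via methyl keto ester 22 (not isolated)
Conditions: NaH, (MeO)2CO, toluene, 100 °C; aq. HCl
Reagents that add atoms: dimethyl carbonate, COC(=O)OC
Why: Claisen condensation of the methyl ketone enolate with dimethyl carbonate and lactonization by the phenoxide is the classical 4-hydroxycoumarin synthesis from 2-hydroxyacetophenones, and with methoxide as the only alkoxide any exchange at the methyl enol ether of unit B is degenerate.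

Step 13
Reactants: 23 8-[7-(benzyloxy)-4-methoxy-5-methyl-2-oxo-2H-chromen-6-yl]-4-hydroxy-7-methoxy-5-methyl-2H-chromen-2-one
Product: 24 8-[7-(benzyloxy)-4-methoxy-5-methyl-2-oxo-2H-chromen-6-yl]-4,7-dimethoxy-5-methyl-2H-chromen-2-one
Conditions: Me2SO4, K2CO3, acetone, reflux
Reagents that add atoms: dimethyl sulfate, COS(=O)(=O)OC
Why: The same O-methylation of a 4-hydroxycoumarin as in step 8, with C7'-O again masked as its benzyl ether.

Step 14
Reactants: 24 8-[7-(benzyloxy)-4-methoxy-5-methyl-2-oxo-2H-chromen-6-yl]-4,7-dimethoxy-5-methyl-2H-chromen-2-one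
Product: 25 8-(7-hydroxy-4-methoxy-5-methyl-2-oxo-2H-chromen-6-yl)-4,7-dimethoxy-5-methyl-2H-chromen-2-one
Conditions: H2 (1 atm), Pd/C, EtOAc/MeOH, rt
Reagents that add atoms: none
Why: Hydrogenolysis of the benzyl ether over Pd/C at ambient pressure leaves the methyl ethers and the enol-ether double bonds of both pyranone rings untouched.

Compound list
1 | 3,5-dimethoxytoluene | COc1cc(C)cc(OC)c1 | starting material
2 | (2,6-dimethoxy-4-methylphenyl)lithium (not isolated) | [Li]c1c(OC)cc(C)cc1OC | intermediate
3 | 2-(2,6-dimethoxy-4-methylphenyl)ethanol | COc1cc(C)cc(OC)c1CCO | intermediate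
4 | (2,6-dimethoxy-4-methylphenyl)acetaldehyde (not isolated) | COc1cc(C)cc(OC)c1CC=O | intermediate
5 | (2,6-dimethoxy-4-methylphenyl)acetic acid | COc1cc(C)cc(OC)c1CC(=O)O | intermediate
6 | 2,2,6-trimethyl-4H-1,3-dioxin-4-one | CC1=CC(=O)OC(C)(C)O1 | starting material
7 | (2,6-dimethoxy-4-methylphenyl)acetyl chloride (not isolated) | COc1cc(C)cc(OC)c1CC(Cl)=O | intermediate
8 | lithium 2,2-dimethyl-6-methylidene-1,3-dioxin-4-olate, the lithium dienolate of 6 (not isolated) | C=C1C=C(O[Li])OC(C)(C)O1 | intermediate
9 | 6-[3-(2,6-dimethoxy-4-methylphenyl)-2-oxopropyl]-2,2-dimethyl-4H-1,3-dioxin-4-one | COc1cc(C)cc(OC)c1CC(=O)CC1=CC(=O)OC(C)(C)O1 | intermediate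
10 | N-methoxy-N-methylacetamide | CON(C)C(C)=O | starting material
11 | dilithium dianion of 9, enolate on the dioxinone side and carbanion at the benzylic carbon (not isolated) | [Li]C(c1c(OC)cc(C)cc1OC)C(O[Li])=CC1=CC(=O)OC(C)(C)O1 | intermediate
12 | 6-[3-(2,6-dimethoxy-4-methylphenyl)-2,4-dioxopentyl]-2,2-dimethyl-4H-1,3-dioxin-4-one (enolizable, no fixed configuration) | CC(=O)C(c1c(OC)cc(C)cc1OC)C(=O)CC1=CC(=O)OC(C)(C)O1 | intermediate
13 | 6-(2,6-dimethoxy-4-methylphenyl)-5-hydroxy-2,2,5-trimethyl-5,6-dihydro-4H-1,3-benzodioxine-4,7(8H)-dione, mixture of diastereomers (not isolated) | CC1(O)C(c2c(OC)cc(C)cc2OC)C(=O)CC2=C1C(=O)OC(C)(C)O2 | intermediate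
14 | 6-(2,6-dimethoxy-4-methylphenyl)-7-hydroxy-2,2,5-trimethyl-4H-1,3-benzodioxin-4-one | CC1(C)OC(=O)c2c(C)c(-c3c(OC)cc(C)cc3OC)c(O)cc2O1 | intermediate
15 | 7-(benzyloxy)-6-(2,6-dimethoxy-4-methylphenyl)-2,2,5-trimethyl-4H-1,3-benzodioxin-4-one | CC1(C)OC(=O)c2c(C)c(-c3c(OC)cc(C)cc3OC)c(OCc3ccccc3)cc2O1 | intermediate
16 | tert-butyl 3-[4-(benzyloxy)-3-(2,6-dimethoxy-4-methylphenyl)-6-hydroxy-2-methylphenyl]-3-oxopropanoate (not isolated) | CC(C)(C)OC(=O)CC(=O)c1c(O)cc(OCc2ccccc2)c(-c2c(OC)cc(C)cc2OC)c1C | intermediate
17 | 7-(benzyloxy)-6-(2,6-dimethoxy-4-methylphenyl)-4-hydroxy-5-methyl-2H-chromen-2-one | COc1cc(C)cc(OC)c1-c1c(OCc2ccccc2)cc2oc(=O)cc(O)c2c1C | intermediate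
18 | 7-(benzyloxy)-6-(2,6-dimethoxy-4-methylphenyl)-4-methoxy-5-methyl-2H-chromen-2-one | COc1cc(C)cc(OC)c1-c1c(OCc2ccccc2)cc2oc(=O)cc(OC)c2c1C | intermediate
19 | 6-(3-acetyl-2,6-dimethoxy-4-methylphenyl)-7-(benzyloxy)-4-methoxy-5-methyl-2H-chromen-2-one (racemic axis) | CC(=O)c1c(C)cc(OC)c(-c2c(OCc3ccccc3)cc3oc(=O)cc(OC)c3c2C)c1OC | intermediate
20 | 6-(3-acetyl-2-hydroxy-6-methoxy-4-methylphenyl)-7-hydroxy-4-methoxy-5-methyl-2H-chromen-2-one (racemic axis) | CC(=O)c1c(C)cc(OC)c(-c2c(O)cc3oc(=O)cc(OC)c3c2C)c1O | intermediate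
21 | 6-(3-acetyl-2-hydroxy-6-methoxy-4-methylphenyl)-7-(benzyloxy)-4-methoxy-5-methyl-2H-chromen-2-one (racemic axis) | CC(=O)c1c(C)cc(OC)c(-c2c(OCc3ccccc3)cc3oc(=O)cc(OC)c3c2C)c1O | intermediate
22 | methyl 3-{3-[7-(benzyloxy)-4-methoxy-5-methyl-2-oxo-2H-chromen-6-yl]-2-hydroxy-4-methoxy-6-methylphenyl}-3-oxopropanoate (racemic axis, not isolated) | COC(=O)CC(=O)c1c(C)cc(OC)c(-c2c(OCc3ccccc3)cc3oc(=O)cc(OC)c3c2C)c1O | intermediate
23 | 8-[7-(benzyloxy)-4-methoxy-5-methyl-2-oxo-2H-chromen-6-yl]-4-hydroxy-7-methoxy-5-methyl-2H-chromen-2-one (racemic axis) | COc1cc(C)c2c(O)cc(=O)oc2c1-c1c(OCc2ccccc2)cc2oc(=O)cc(OC)c2c1C | intermediate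
24 | 8-[7-(benzyloxy)-4-methoxy-5-methyl-2-oxo-2H-chromen-6-yl]-4,7-dimethoxy-5-methyl-2H-chromen-2-one (racemic axis) | COc1cc(C)c2c(OC)cc(=O)oc2c1-c1c(OCc2ccccc2)cc2oc(=O)cc(OC)c2c1C | intermediate
25 | 8-(7-hydroxy-4-methoxy-5-methyl-2-oxo-2H-chromen-6-yl)-4,7-dimethoxy-5-methyl-2H-chromen-2-one, CNP0113839.0 (racemic axis) | COc1cc(C)c2c(OC)cc(=O)oc2c1-c1c(O)cc2oc(=O)cc(OC)c2c1C | target

Total step count: 14.
Longest linear sequence: 14 steps (1 to 25); the route is fully linear, with 6 and 10 entering as side components.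

Steps most likely to fail

Step 4. The benzylic terminus of dianion 11 is flanked by two methoxy groups, so proton transfer from the acetamide or acylation on oxygen may outrun carbon-carbon bond formation. The fallback sets out from 9 and returns at 12. The same dianion (LiN(CHMe2)2, THF, -78 °C) is added to acetaldehyde, a smaller and far more reactive electrophile, to give the aldol 6-[3-(2,6-dimethoxy-4-methylphenyl)-4-hydroxy-2-oxopentyl]-2,2-dimethyl-4H-1,3-dioxin-4-one F1 as a mixture of diastereomers. Dess-Martin oxidation (CH2Cl2, rt) of the secondary alcohol should then deliver 12, with both stereocentres of F1 lost.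

Step 5. Under amine base the substrate may rest as the enolate of its 2-aryl-1,3-diketone, which switches off the acetyl carbonyl as an electrophile. Slow ring closure would then leave time for retro-Claisen loss of the acetyl group or for closure through oxygen. The fallback sets out from 12 and returns at 14, and it forms the same C4a'-C5' bond and the same ring.
- Heating 12 in toluene (110 °C) expels acetone, and the acylketene is trapped by the enol oxygen to give 6-[1-(2,6-dimethoxy-4-methylphenyl)-2-oxopropyl]-4-hydroxy-2H-pyran-2-one F2.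
- Aqueous KOH at rt opens the pyranone to the triketo acid polyanion, which closes by aldol reaction and aromatizes. This is the classical base-induced rearrangement of 6-acetonyl-4-hydroxypyranones to orsellinic acids, and it should give 5-(2,6-dimethoxy-4-methylphenyl)-2,4-dihydroxy-6-methylbenzoic acid F3.
- Acetone, (CF3CO)2O and CF3CO2H then close the acetonide to 14.

Step 7. The acyl carbon of 15 lies between the C5' methyl group and the acetal oxygen, so addition of the bulky ester enolate may be slow, with self-condensation of the enolate on warming. The fallback sets out from 15 and returns at 18, bypassing 17 and step 8.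
- Methanolysis with K2CO3 in MeOH, in which the small methoxide opens the acetonide, gives methyl 4-(benzyloxy)-5-(2,6-dimethoxy-4-methylphenyl)-2-hydroxy-6-methylbenzoate F4.
- With ketenylidenetriphenylphosphorane (Ph3P=C=C=O, toluene, reflux) the phenol adds to the cumulene to form the ester ylide methyl 4-(benzyloxy)-5-(2,6-dimethoxy-4-methylphenyl)-6-methyl-2-[(triphenylphosphoranylidene)acetoxy]benzoate F5, which is not isolated.
- Intramolecular Wittig reaction of F5 with the neighbouring ester carbonyl closes the 4-methoxypyranone and gives 18.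

Further compounds
F1 | step 4 | 6-[3-(2,6-dimethoxy-4-methylphenyl)-4-hydroxy-2-oxopentyl]-2,2-dimethyl-4H-1,3-dioxin-4-one (mixture of diastereomers) | CC(O)C(c1c(OC)cc(C)cc1OC)C(=O)CC1=CC(=O)OC(C)(C)O1
F2 | step 5 | 6-[1-(2,6-dimethoxy-4-methylphenyl)-2-oxopropyl]-4-hydroxy-2H-pyran-2-one | CC(=O)C(c1c(OC)cc(C)cc1OC)c1cc(O)cc(=O)o1
F3 | step 5 | 5-(2,6-dimethoxy-4-methylphenyl)-2,4-dihydroxy-6-methylbenzoic acid | Cc1c(C(=O)O)c(O)cc(O)c1-c1c(OC)cc(C)cc1OC
F4 | step 7 | methyl 4-(benzyloxy)-5-(2,6-dimethoxy-4-methylphenyl)-2-hydroxy-6-methylbenzoate | COC(=O)c1c(O)cc(OCc2ccccc2)c(-c2c(OC)cc(C)cc2OC)c1C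
F5 | step 7 | methyl 4-(benzyloxy)-5-(2,6-dimethoxy-4-methylphenyl)-6-methyl-2-[(triphenylphosphoranylidene)acetoxy]benzoate | COC(=O)c1c(OC(=O)C=P(c2ccccc2)(c2ccccc2)c2ccccc2)cc(OCc2ccccc2)c(-c2c(OC)cc(C)cc2OC)c1C
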